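The target is a cis-(2S,3R)-2,3-diaryl-2,3-dihydrobenzofuran, formally dihydroresveratrol (ring A plus bibenzyl arm) joined to a stilbene unit (C2, C3). Everything rests on cutting O1–C2 and C3a–C3. The key step exploits that C3 is doubly benzylic and C2 bears O1: at the ketone level C2–C3 is a deoxybenzoin with one enolisable carbon. Its enolate is arylated by palladium at C3a of brominated, MOM-protected dihydroresveratrol. Acid added to the same flask frees the C7a oxygen, which condenses with the C2 carbonyl. Both halves are thus joined as a flat benzofuran. Enantioselective syn hydrogenation of C2=C3 then sets the contra-thermodynamic cis pair, and neutral hydrogenolysis ends the route.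

Key step: step 4

Remark 1: the two descriptors of the SMILES place both aryl groups on the same face of the dihydrofuran ring, so the target is the cis isomer, (2S,3R). Benzofuran numbering is used throughout (O1, C2, C3, C3a, C4 to C7, C7a), and ring A is the benzo ring.
Remark 2: compounds 1, 4 and 5 are taken to be catalogue compounds.
Remark 3: the sense of induction in step 6 cannot be predicted safely for a 2,3-diaryl substrate. Both ligand antipodes are available, the one that leads to (2S,3R) is to be fixed in a trial run, and (R,R) is written here.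

Step 1
Reactants: 1 dihydroresveratrol, 5-[2-(4-hydroxyphenyl)ethyl]benzene-1,3-diol
Product: 2 1,3-bis(methoxymethoxy)-5-{2-[4-(methoxymethoxy)phenyl]ethyl}benzene
Conditions: NaH, MOMCl, DMF, 0 °C to rt
Reagents that add atoms: chloromethyl methyl ether (MOMCl), COCCl
Why: Williamson-type O-alkylation of the three sodium phenoxides is unselective by design, and the MOM acetals withstand NBS and the alkoxide base of step 4 but fall in acid at the moment the C7a oxygen is needed.

Step 2
Reactants: 2 1,3-bis(methoxymethoxy)-5-{2-[4-(methoxymethoxy)phenyl]ethyl}benzene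
Product: 3 2-bromo-1,5-bis(methoxymethoxy)-3-{2-[4-(methoxymethoxy)phenyl]ethyl}benzene
Conditions: NBS (1.0 equiv), MeCN, 0 °C, dark
Reagents that add atoms: N-bromosuccinimide (NBS), O=C1CCC(=O)N1Br
Why: Electrophilic aromatic bromination picks ring A, which two meta-placed acetal oxygens activate in concert, and there the position beside the arm (ortho to one OMOM, para to the other) rather than the more shielded site between the two OMOM groups; the two reactive positions are equivalent by symmetry, so this step marks C3a and decides which oxygen becomes O1.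

Step 3
Reactants: 4 1-[4-(benzyloxy)phenyl]ethanone; 5 1,3-bis(benzyloxy)-5-bromobenzene
Product: 6 2-[3,5-bis(benzyloxy)phenyl]-1-[4-(benzyloxy)phenyl]ethanone
Conditions: Pd2(dba)3, Xantphos, NaOt-Bu, toluene, 80 °C
Reagents that add atoms: none
Why: Palladium-catalysed ketone α-arylation (Buchwald–Hartwig type) of the methyl ketone enolate, in which the wide-bite-angle ligand and the lower reactivity of the more hindered product enolate should hold the reaction at monoarylation.

Step 4
Reactants: 3 2-bromo-1,5-bis(methoxymethoxy)-3-{2-[4-(methoxymethoxy)phenyl]ethyl}benzene; 6 2-[3,5-bis(benzyloxy)phenyl]-1-[4-(benzyloxy)phenyl]ethanone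
Product: 9 3-[3,5-bis(benzyloxy)phenyl]-2-[4-(benzyloxy)phenyl]-4-[2-(4-hydroxyphenyl)ethyl]-1-benzofuran-6-ol, via MOM-protected triaryl ketone 7 (not isolated), via trihydroxy triaryl ketone 8 (not isolated)
Conditions: Pd2(dba)3, P(t-Bu)3·HBF4, NaOt-Bu (2.5 equiv), toluene, 100 °C; then HCl in MeOH, 60 °C, same flask
Reagents that add atoms: none
Why: Oxidative addition of zerovalent palladium into the C–Br bond of 3, exchange of bromide for the sodium enolate of 6 and reductive elimination forge C3a–C3 and give ketone 7; methanolic HCl then strips the three MOM acetals, the freed C7a hydroxyl of 8 adds to the C2 carbonyl and the hemiketal loses water, which forges O1–C2. The closest known reaction type is the one-pot benzofuran synthesis by palladium-catalysed enolate arylation of ortho-bromophenols followed by acid cyclodehydration (Buchwald–Hartwig-type ketone α-arylation). The furan ring closes by 5-exo-trig attack of oxygen on the carbonyl carbon, followed by aromatising dehydration. No stereocentre survives the step: C3 of 7 forms racemic and becomes trigonal in 9, so both stereocentres are left to step 6. Regiochemistry is fully encoded, since the bromine fixes C3a on ring A, 6 has a single enolisable carbon so that the 3,5-dioxygenated ring ends at C3 and the 4-oxygenated ring at C2, and only the hydroxyl ortho to C3a can reach the carbonyl. The benzyl ethers survive the base and the methanolic HCl, and P(t-Bu)3 is chosen because the bromide is electron-rich and flanked on both sides.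

Step 5
Reactants: 9 3-[3,5-bis(benzyloxy)phenyl]-2-[4-(benzyloxy)phenyl]-4-[2-(4-hydroxyphenyl)ethyl]-1-benzofuran-6-ol
Product: 10 6-(benzyloxy)-3-[3,5-bis(benzyloxy)phenyl]-2-[4-(benzyloxy)phenyl]-4-{2-[4-(benzyloxy)phenyl]ethyl}-1-benzofuran
Conditions: BnBr, K2CO3, DMF, rt
Reagents that add atoms: benzyl bromide (BnBr), BrCc1ccccc1
Why: Williamson ether synthesis caps the two phenols freed in step 4, so that no acidic OH meets the base-activated catalyst of step 6 and all five protecting groups can leave together under neutral conditions.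

Step 6
Reactants: 10 6-(benzyloxy)-3-[3,5-bis(benzyloxy)phenyl]-2-[4-(benzyloxy)phenyl]-4-{2-[4-(benzyloxy)phenyl]ethyl}-1-benzofuran
Product: 11 (2S,3R)-6-(benzyloxy)-3-[3,5-bis(benzyloxy)phenyl]-2-[4-(benzyloxy)phenyl]-4-{2-[4-(benzyloxy)phenyl]ethyl}-2,3-dihydro-1-benzofuran (aryl groups at C2 and C3 cis)
Conditions: Ru(cod)(2-methylallyl)2 (10 mol %), (R,R)-1,3-bis[1-(naphthalen-1-yl)ethyl]imidazolinium tetrafluoroborate (20 mol %), KOt-Bu, toluene, 70 °C; then 10, H2 (100 bar), 60 °C
Reagents that add atoms: none
Why: Proposed new method: the chiral ruthenium bis(NHC) hydride should bind one face of the electron-rich C2=C3 enol-ether bond of the furan ring and deliver both hydrogens to that face (syn addition), so the aryl groups at C2 and C3 must end cis, while the C2-symmetric naphthylethyl pocket selects the face that gives (2S,3R); the closest known reaction type is the ruthenium–NHC-catalysed asymmetric hydrogenation of 2-aryl- and 2-alkylbenzofurans, which has not been shown on fully substituted 2,3-diarylbenzofurans, whereas heterogeneous syn hydrogenation of 2,3-disubstituted benzofurans to cis products is established.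

Step 7
Reactants: 11 (2S,3R)-pentabenzyl cis-dihydrobenzofuran
Product: 12 5-{(2S,3R)-6-hydroxy-2-(4-hydroxyphenyl)-4-[2-(4-hydroxyphenyl)ethyl]-2,3-dihydro-1-benzofuran-3-yl}benzene-1,3-diol (target, cis)
Conditions: H2 (1 atm), 10% Pd/C, EtOAc/MeOH, rt; filtration and purification without acid or base
Reagents that add atoms: none
Why: Catalytic hydrogenolysis should cleave the five unhindered primary benzyl aryl ethers faster than the hindered secondary C2–O1 bond, and the neutral medium avoids the acid- or base-induced opening at C2 (benzylic cation or para-quinone methide) that would epimerise the cis pair to trans, so both stereocentres are kept.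

Compound list
1 | dihydroresveratrol, 5-[2-(4-hydroxyphenyl)ethyl]benzene-1,3-diol | Oc1ccc(CCc2cc(O)cc(O)c2)cc1 | starting material
2 | 1,3-bis(methoxymethoxy)-5-{2-[4-(methoxymethoxy)phenyl]ethyl}benzene | COCOc1ccc(CCc2cc(OCOC)cc(OCOC)c2)cc1 | intermediate
3 | 2-bromo-1,5-bis(methoxymethoxy)-3-{2-[4-(methoxymethoxy)phenyl]ethyl}benzene | COCOc1ccc(CCc2cc(OCOC)cc(OCOC)c2Br)cc1 | intermediate
4 | 1-[4-(benzyloxy)phenyl]ethanone | CC(=O)c1ccc(OCc2ccccc2)cc1 | starting material
5 | 1,3-bis(benzyloxy)-5-bromobenzene | Brc1cc(OCc2ccccc2)cc(OCc2ccccc2)c1 | starting material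
6 | 2-[3,5-bis(benzyloxy)phenyl]-1-[4-(benzyloxy)phenyl]ethanone | O=C(Cc1cc(OCc2ccccc2)cc(OCc2ccccc2)c1)c1ccc(OCc2ccccc2)cc1 | intermediate
7 | MOM-protected triaryl ketone (racemic, not isolated), 2-[3,5-bis(benzyloxy)phenyl]-1-[4-(benzyloxy)phenyl]-2-(2,4-bis(methoxymethoxy)-6-{2-[4-(methoxymethoxy)phenyl]ethyl}phenyl)ethanone | O=C(c1ccc(OCc2ccccc2)cc1)C(c1cc(OCc2ccccc2)cc(OCc2ccccc2)c1)c1c(OCOC)cc(OCOC)cc1CCc1ccc(OCOC)cc1 | intermediate
8 | trihydroxy triaryl ketone (racemic, not isolated), 2-[3,5-bis(benzyloxy)phenyl]-1-[4-(benzyloxy)phenyl]-2-{2,4-dihydroxy-6-[2-(4-hydroxyphenyl)ethyl]phenyl}ethanone | O=C(c1ccc(OCc2ccccc2)cc1)C(c1cc(OCc2ccccc2)cc(OCc2ccccc2)c1)c1c(O)cc(O)cc1CCc1ccc(O)cc1 | intermediate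
9 | 3-[3,5-bis(benzyloxy)phenyl]-2-[4-(benzyloxy)phenyl]-4-[2-(4-hydroxyphenyl)ethyl]-1-benzofuran-6-ol | Oc1ccc(CCc2cc(O)cc3oc(-c4ccc(OCc5ccccc5)cc4)c(-c4cc(OCc5ccccc5)cc(OCc5ccccc5)c4)c23)cc1 | intermediate
10 | 6-(benzyloxy)-3-[3,5-bis(benzyloxy)phenyl]-2-[4-(benzyloxy)phenyl]-4-{2-[4-(benzyloxy)phenyl]ethyl}-1-benzofuran | c1ccc(COc2ccc(CCc3cc(OCc4ccccc4)cc4oc(-c5ccc(OCc6ccccc6)cc5)c(-c5cc(OCc6ccccc6)cc(OCc6ccccc6)c5)c34)cc2)cc1 | intermediate
11 | (2S,3R)-6-(benzyloxy)-3-[3,5-bis(benzyloxy)phenyl]-2-[4-(benzyloxy)phenyl]-4-{2-[4-(benzyloxy)phenyl]ethyl}-2,3-dihydro-1-benzofuran (cis) | c1ccc(COc2ccc(CCc3cc(OCc4ccccc4)cc4c3[C@@H](c3cc(OCc5ccccc5)cc(OCc5ccccc5)c3)[C@@H](c3ccc(OCc5ccccc5)cc3)O4)cc2)cc1 | intermediate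
12 | 5-{(2S,3R)-6-hydroxy-2-(4-hydroxyphenyl)-4-[2-(4-hydroxyphenyl)ethyl]-2,3-dihydro-1-benzofuran-3-yl}benzene-1,3-diol (cis) | Oc1ccc(CCc2cc(O)cc3c2[C@@H](c2cc(O)cc(O)c2)[C@@H](c2ccc(O)cc2)O3)cc1 | target

Total step count: 7
Longest linear sequence: 6 (steps 1, 2, 4, 5, 6, 7)

Steps most likely to fail

1. Step 6 (the labelled step).
- What may go wrong: the fully substituted C2=C3 bond is shielded by two twisted aryl rings and by the arm at C4, so it may not reach the metal. Facial selectivity may also be poor, or electron-rich benzene rings may be over-reduced under the forcing pressure.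
- Fallback (known chemistry, resolution in place of asymmetric catalysis): this sets out from 10. Heterogeneous hydrogenation over 10% Pd/C (H2, 50 bar, EtOAc/MeOH, 50 °C) removes the benzyl groups and adds hydrogen syn from the metal surface. This should give the racemic cis-dihydrobenzofuran pentaphenol F1.
- F1 is separated by preparative chromatography on an amylose tris(3,5-dimethylphenylcarbamate) phase. The (2S,3R) antipode is 12, where the fallback rejoins the route.

2. Step 4 (key step).
- What may go wrong: oxidative addition into the electron-rich, doubly ortho-flanked bromide may be slow, and reductive elimination to a very crowded triaryl carbon may be hindered. Either would let protodebromination of 3 take over.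
- Fallback (reversed polarity at C3, no palladium, both bonds still made in one operation): this sets out from 6 and from unprotected 1. α-Bromination of 6 (CuBr2, EtOAc/CHCl3, reflux) gives the α-bromo deoxybenzoin F2.
- F2 is heated with 1 on neutral Al2O3 in xylene. Friedel–Crafts-type ortho C-alkylation of the resorcinol ring by the C–Br carbon is followed by cyclodehydration of the neighbouring phenol onto the ketone.
- The fallback comes back to the route at 9 and bypasses 2 and 3. Its price is weaker control over which ring A position attacks, because no halogen marks C3a.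

3. Step 7.
- What may go wrong: competing hydrogenolysis of the benzylic C2–O1 bond of the strained cis ring may open the dihydrofuran before the last benzyl ether has gone.
- Fallback (change of protecting-group strategy): this sets out from 9. The three benzyl ethers are removed at the benzofuran stage, where no saturated benzylic ring C–O bond exists (H2, 1 atm, 10% Pd/C, EtOAc/MeOH). This gives the benzofuran pentaphenol F3.
- Silylation (TBSCl, imidazole, DMF) gives the penta-TBS benzofuran F4.
- Hydrogenation under the conditions of step 6 gives the (2S,3R)-cis penta-TBS dihydrobenzofuran F5.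
- Near-neutral fluoride (Et3N·3HF, THF, rt) frees the phenols, and the fallback comes back at 12.

Further compounds
F1 | step 6 | racemic cis-5-{6-hydroxy-2-(4-hydroxyphenyl)-4-[2-(4-hydroxyphenyl)ethyl]-2,3-dihydro-1-benzofuran-3-yl}benzene-1,3-diol, written as both antipodes | Oc1ccc(CCc2cc(O)cc3c2[C@@H](c2cc(O)cc(O)c2)[C@@H](c2ccc(O)cc2)O3)cc1.Oc1ccc(CCc2cc(O)cc3c2[C@H](c2cc(O)cc(O)c2)[C@H](c2ccc(O)cc2)O3)cc1
F2 | step 4 | 2-bromo-2-[3,5-bis(benzyloxy)phenyl]-1-[4-(benzyloxy)phenyl]ethanone (racemic) | O=C(c1ccc(OCc2ccccc2)cc1)C(Br)c1cc(OCc2ccccc2)cc(OCc2ccccc2)c1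
F3 | step 7 | 5-{6-hydroxy-2-(4-hydroxyphenyl)-4-[2-(4-hydroxyphenyl)ethyl]-1-benzofuran-3-yl}benzene-1,3-diol | Oc1ccc(CCc2cc(O)cc3oc(-c4ccc(O)cc4)c(-c4cc(O)cc(O)c4)c23)cc1
F4 | step 7 | penta-O-(tert-butyldimethylsilyl) ether of F3 | CC(C)(C)[Si](C)(C)Oc1ccc(CCc2cc(O[Si](C)(C)C(C)(C)C)cc3oc(-c4ccc(O[Si](C)(C)C(C)(C)C)cc4)c(-c4cc(O[Si](C)(C)C(C)(C)C)cc(O[Si](C)(C)C(C)(C)C)c4)c23)cc1
F5 | step 7 | (2S,3R)-cis-2,3-dihydro derivative of F4 | CC(C)(C)[Si](C)(C)Oc1ccc(CCc2cc(O[Si](C)(C)C(C)(C)C)cc3c2[C@@H](c2cc(O[Si](C)(C)C(C)(C)C)cc(O[Si](C)(C)C(C)(C)C)c2)[C@@H](c2ccc(O[Si](C)(C)C(C)(C)C)cc2)O3)cc1
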